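Tuesday's run at 0.036 M and Sunday's at 0.31 M lay on the table when the meeting opened, and the analyst reported that their curves of target run together.

| run | time / h | target / % |
|---|---|---|
| Tuesday's | 0.200 | 2.9 |
| Tuesday's | 0.667 | 7.6 |
| Tuesday's | 1.00 | 10.9 |
| Tuesday's | 1.50 | 14.9 |
| Tuesday's | 2.50 | 22.7 |
| Tuesday's | 3.00 | 24.8 |
| Tuesday's | 4.00 | 31.0 |
| Sunday's | 0.500 | 5.7 |
| Sunday's | 1.00 | 10.5 |
| Sunday's | 1.50 | 15.6 |
| Sunday's | 2.50 | 21.9 |
| Sunday's | 3.00 | 26.4 |
| Sunday's | 4.00 | 31.3 |

(readings scatter by 0.5 percentage points)

At 1.00 h she read 10.9% and 10.5%. At 4.0 h she read 31.0% and 31.3%, a gap of 0.3 percentage points, which is less than the scatter of a single reading, 0.5 points.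

The process chemist proposed a zero for the scale: a flask of first-order steps, each taking one molecule at a time, gives percent curves that ignore the charge. Among the candidate steps, substrate + intermediate C is the one in which two species must meet, so she looked there for any departure from that zero. Sunday's charge was 8.61 times Tuesday's, she said, and still the gap stayed inside the scatter.

The shift leader objected that elm, at 0.025 M, lies below Tuesday's charge. The process chemist answered that she expected a flask thinner than Tuesday's to lie nearer that zero, and that oak, at 0.20 M, lies below Sunday's charge.

The meeting agreed to carry one number, the four-hour yield, meaning the part of the charge found as target at 4.0 h, taken as the mean of both runs: 31.1%.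

| setting | Tuesday's | Sunday's | elm | maple | cedar | oak |
|---|---|---|---|---|---|---|
| substrate | 0.036 M | 0.31 M | 0.025 M | 0.050 M | 0.10 M | 0.20 M |
| remark | run made earlier | run made earlier |  |  |  |  |
| time |  |  | 4.0 h | 4.0 h | 4.0 h | 4.0 h |

- [target] at the end for elm, maple, cedar, oak, in this order
- how the row runs (rises, then falls / falls all the way / rises all the way / falls, then rises / hardly changes)

- a species is counted by the substrate in it: one side product counts as two
- candidate steps: substrate -> target; substrate + intermediate C -> side product; intermediate A <-> intermediate B; substrate <-> intermediate A; intermediate B <-> intermediate C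
- "hardly changes" means that all values lie within two and a half points (for a concentration: within two and a half percent of the largest)

My own reckoning multiplies that yield by each charge and gives 0.00778 M, 0.0156 M, 0.0312 M and 0.0622 M, a row that rises with the charge.

The forecast, which gave 0.0078 M, 0.0156 M, 0.0311 M and 0.0622 M, a row that rises all the way, held that “the yield doesn't depend on concentration”.

The flasks give 0.00780 M, 0.0156 M, 0.0312 M and 0.0623 M, and the row rises all the way.

    substrate → target (k = 0.120 h⁻¹)
    substrate + intermediate C → side product (k = 1.20 M⁻¹ h⁻¹)
    intermediate A ⇌ intermediate B (K = 0.160, k = 0.180 h⁻¹)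
    substrate ⇌ intermediate A (K = 0.900, k = 0.140 h⁻¹)
    intermediate B ⇌ intermediate C (K = 0.320, k = 0.330 h⁻¹)

In elm, the half-life of intermediate C by the pairing with substrate, taken by itself at the charged concentrations, is 23 h, ten times the 2.1 h half-life of intermediate B by its forward conversion into intermediate C, and at 4.00 h side product stands at 0.0396% beside 31.2% of target, while the four-hour yield of 31.1% on elm's charge gives 0.00778 M. Oak, with the highest charge of the row, holds 0.296% of side product at 4.00 h, less than its 31.2% of target, and the same yield on its charge gives 0.0622 M against 0.0623 M in the flask.

The readings are simulated for substances that don't exist; noise was put on by code.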